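**Retrosynthetic overview**
- The A and B rings are bought intact; only the pyranone C ring is built, and it is built last by O1–C2 cyclodehydration of an o-hydroxyaryl 1,3-diketone.
- The diketone comes from C-acylation (C2–C3 bond) of the methyl-ketone enolate of 2,6-dihydroxy-3,4,5-trimethoxyacetophenone with 2,4,5-trimethoxybenzoyl chloride.
- The symmetric 2,6-dihydroxy ketone comes from a twofold ketone-directed ortho C–H oxygenation of commercial 3,4,5-trimethoxyacetophenone (the proposed new step).
- Because the two phenols are equivalent, one becomes the ring oxygen and the other the 5-OH, so no protecting group or selective demethylation is needed.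

Assumption: the target has no stereocentre and is achiral, so "single enantiomer" is read as the single constitutional isomer drawn and no stereocontrol is required.

Step 1
Reactants: 1 3,4,5-trimethoxyacetophenone
Product: 4 1-(2,6-dihydroxy-3,4,5-trimethoxyphenyl)ethan-1-one, via mono-trifluoroacetate ester 2 (not isolated), via bis-trifluoroacetate ester 3 (not isolated)
Conditions: Pd(TFA)2 (10 mol%), K2S2O8 (4.5 equiv, two portions), TFA/TFAA 9:1, 50 °C, 16 h; then H2O/MeCN, rt
Reagents that add atoms: trifluoroacetic acid, OC(=O)C(F)(F)F (supplies the two new oxygen atoms; the CF3CO groups of 2 and 3 are lost again on quench)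
Why: Proposed new method: one-pot twofold ketone-directed Pd(II)/Pd(IV) ortho-C–H oxygenation — the weakly coordinating acetyl oxygen guides carboxylate-assisted (CMD) palladation to C2, peroxodisulfate oxidises the five-membered palladacycle to Pd(IV), and C–O reductive elimination gives aryl trifluoroacetate 2; in TFA/TFAA the new oxygen stays acylated, so it neither chelates Pd (as a free o-hydroxy ketone would) nor exposes the ring to over-oxidation, and because it sits meta to the remaining C6–H (still ortho/para to two OMe groups) the carbonyl can turn and direct an identical second cycle to 3; C2 and C6 are the only ring C–H bonds, so there is no regiochemical question, and the labile aryl trifluoroacetates hydrolyse on aqueous quench to the symmetric diol 4; closest known reaction type: Pd- or Ru-catalysed ketone-directed mono-ortho-hydroxylation of aryl ketones with persulfate or hypervalent iodine oxidants in TFA/TFAA; no stereocentre is created.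

Step 2
Reactants: 5 2,4,5-trimethoxybenzoic acid
Product: 6 2,4,5-trimethoxybenzoyl chloride
Conditions: (COCl)2 (1.3 equiv), DMF (cat.), CH2Cl2, 0 °C to rt; evaporate, use crude
Reagents that add atoms: oxalyl chloride, O=C(Cl)C(=O)Cl
Why: Standard Vilsmeier-catalysed conversion of a carboxylic acid into its acid chloride, to which the aryl methyl ethers and the electron-rich ring are inert at room temperature.

Step 3
Reactants: 4 1-(2,6-dihydroxy-3,4,5-trimethoxyphenyl)ethan-1-one; 6 2,4,5-trimethoxybenzoyl chloride
Product: 8 1-(2,6-dihydroxy-3,4,5-trimethoxyphenyl)-3-(2,4,5-trimethoxyphenyl)propane-1,3-dione, via trilithium enolate 7 (not isolated)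
Conditions: LiHMDS (4.2 equiv), THF, −78 to −10 °C, Ar; then 6 (1.05 equiv), −78 °C to rt; aq. HCl work-up
Reagents that add atoms: lithium hexamethyldisilazide, [Li+].C[Si](C)(C)[N-][Si](C)(C)C (its lithium is held only in 7 and leaves no atom in 8)
Why: Claisen-type C-acylation of a polylithiated o-hydroxyacetophenone, in which excess base masks both phenols as lithium phenoxides so the methyl-ketone enolate is the most nucleophilic site, any O-acylated material is funnelled to the same diketone by Baker–Venkataraman O-to-C acyl transfer, and the fourth equivalent of base protects the product as its diketonate; no stereocentre is formed.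

Step 4
Reactants: 8 1-(2,6-dihydroxy-3,4,5-trimethoxyphenyl)-3-(2,4,5-trimethoxyphenyl)propane-1,3-dione
Product: 9 Agehoustin E (5-hydroxy-6,7,8-trimethoxy-2-(2,4,5-trimethoxyphenyl)-4H-chromen-4-one)
Conditions: H2SO4 (0.5% v/v), AcOH, 95 °C, 1 h
Reagents that add atoms: none
Why: Acid-catalysed cyclodehydration of an o-hydroxyaryl 1,3-diketone (closing stage of the Baker–Venkataraman flavone synthesis), where the two ortho hydroxyls are equivalent so either ring closure, and any Wessely–Moser ring opening and re-closure, gives the same 5-hydroxy-6,7,8-trimethoxy pattern with the spare phenol left as the chelated 5-OH; no stereocentre is formed.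

**Compound list**
1 | 3,4,5-trimethoxyacetophenone | CC(=O)c1cc(OC)c(OC)c(OC)c1 | starting material
2 | 6-acetyl-2,3,4-trimethoxyphenyl trifluoroacetate | CC(=O)c1cc(OC)c(OC)c(OC)c1OC(=O)C(F)(F)F | intermediate
3 | 2-acetyl-4,5,6-trimethoxy-1,3-phenylene bis(trifluoroacetate) | CC(=O)c1c(OC(=O)C(F)(F)F)c(OC)c(OC)c(OC)c1OC(=O)C(F)(F)F | intermediate
4 | 1-(2,6-dihydroxy-3,4,5-trimethoxyphenyl)ethan-1-one | CC(=O)c1c(O)c(OC)c(OC)c(OC)c1O | intermediate
5 | 2,4,5-trimethoxybenzoic acid | COc1cc(OC)c(C(=O)O)cc1OC | starting material
6 | 2,4,5-trimethoxybenzoyl chloride | COc1cc(OC)c(C(=O)Cl)cc1OC | intermediate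
7 | trilithium 2-(1-oxidoethenyl)-4,5,6-trimethoxybenzene-1,3-diolate | [Li+].[Li+].[Li+].C=C([O-])c1c([O-])c(OC)c(OC)c(OC)c1[O-] | intermediate
8 | 1-(2,6-dihydroxy-3,4,5-trimethoxyphenyl)-3-(2,4,5-trimethoxyphenyl)propane-1,3-dione | COc1cc(OC)c(C(=O)CC(=O)c2c(O)c(OC)c(OC)c(OC)c2O)cc1OC | intermediate
9 | Agehoustin E, 5-hydroxy-6,7,8-trimethoxy-2-(2,4,5-trimethoxyphenyl)-4H-chromen-4-one | COc1cc(OC)c(-c2cc(=O)c3c(O)c(OC)c(OC)c(OC)c3o2)cc1OC | target

**Totals**
Total step count: 4. Longest linear sequence: 3 steps (1 → 4 → 8 → 9). Step 2 is a one-step side branch.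

**Three steps most likely to fail**

Step 1 (the proposed new step). Likely failure modes are a stop at the mono-oxygenated stage, single-electron oxidation of the trimethoxyarene, or oxidation at the acetyl methyl group. The fallback uses known chemistry, sets out from 1 and comes back at 4. Electrophilic ring bromination of 1 with NBS (2.3 equiv, MeCN, dark, 0 to 45 °C) takes the same two positions and gives 1-(2,6-dibromo-3,4,5-trimethoxyphenyl)ethan-1-one F1. Twofold Pd-catalysed hydroxylation of the aryl bromides (Pd2(dba)3, tBuXPhos, KOH, 1,4-dioxane/H2O, 100 °C, then aq. HCl) then converts F1 into 4. This replaces C–H activation by halogenation and cross-coupling.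

Step 3. Likely failure modes are O-acylation or double acylation of the hindered trianion, or air oxidation of the electron-rich polyphenoxide. The fallback sets out from 4 (with 6) and comes back at 8. Both phenols are first aroylated on purpose with 6 (2.4 equiv, pyridine, DMAP cat., CH2Cl2) to give 2-acetyl-4,5,6-trimethoxy-1,3-phenylene bis(2,4,5-trimethoxybenzoate) F2. A classical Baker–Venkataraman rearrangement (KOtBu 2.2 equiv, THF, 0 °C to rt) then moves one aroyl group from oxygen to the enolate carbon intramolecularly and gives 3-hydroxy-4,5,6-trimethoxy-2-[3-oxo-3-(2,4,5-trimethoxyphenyl)propanoyl]phenyl 2,4,5-trimethoxybenzoate F3. Mild saponification of the remaining aryl ester (LiOH, THF/H2O, rt, then aq. HCl) returns 8 and recovers acid 5.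

Step 4. This is the least risky of the three; the possible failure is acid-promoted degradation or incomplete closure of the electron-rich diketone. The fallback sets out from 4 and comes back at 9, avoiding the diketone and the strong acid altogether. Claisen–Schmidt condensation of 4 with commercial 2,4,5-trimethoxybenzaldehyde (COc1cc(OC)c(C=O)cc1OC; 50% aq. KOH, EtOH, rt) gives (E)-1-(2,6-dihydroxy-3,4,5-trimethoxyphenyl)-3-(2,4,5-trimethoxyphenyl)prop-2-en-1-one F4. Iodine-catalysed oxidative cyclisation (I2 10 mol%, DMSO, 120 °C) converts F4 into 9. Symmetry again makes the choice of phenol irrelevant.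

**Further compounds**
F1 | step 1 | 1-(2,6-dibromo-3,4,5-trimethoxyphenyl)ethan-1-one | CC(=O)c1c(Br)c(OC)c(OC)c(OC)c1Br
F2 | step 3 | 2-acetyl-4,5,6-trimethoxy-1,3-phenylene bis(2,4,5-trimethoxybenzoate) | CC(=O)c1c(OC(=O)c2cc(OC)c(OC)cc2OC)c(OC)c(OC)c(OC)c1OC(=O)c1cc(OC)c(OC)cc1OC
F3 | step 3 | 3-hydroxy-4,5,6-trimethoxy-2-[3-oxo-3-(2,4,5-trimethoxyphenyl)propanoyl]phenyl 2,4,5-trimethoxybenzoate | COc1cc(OC)c(C(=O)CC(=O)c2c(O)c(OC)c(OC)c(OC)c2OC(=O)c2cc(OC)c(OC)cc2OC)cc1OC
F4 | step 4 | (E)-1-(2,6-dihydroxy-3,4,5-trimethoxyphenyl)-3-(2,4,5-trimethoxyphenyl)prop-2-en-1-one | COc1cc(OC)c(/C=C/C(=O)c2c(O)c(OC)c(OC)c(OC)c2O)cc1OC
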